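**Retrosynthetic overview**
1. Target 34 is traced back, through removal of the C6 silyl group, catalyst-controlled epoxidation of the C10 vinyl group (oxirane, last ring) and allylic oxidation of the C5 isopropenyl group, to the trans-fused α-methylene-γ-butyrolactone 28.
2. 28 comes from diazophosphonoacetate 25 by the key step: a rhodium-carbenoid 1,5-insertion into a ring C–H bond closes the γ-lactone at the bond between the lactone α-carbon (C11) and ring carbon C7, and an olefination with formaldehyde in the same flask adds the exocyclic methylene.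
3. Enabling feature: in the chair of the six-membered carbocycle (C5–C10) the ester oxygen on C8 is equatorial, so the carbenoid carbon sits 1,5 to the equatorial C–H bond of the ring CH2 group C7; the other neighbour, C9–H, is switched off by its methacrylate oxygen and by quaternary C10.
4. 25 is reached from cis-diol 19, which comes from ene-dione 12 by site-selective carbonyl reduction, reductive α-hydroxylation and axial-selective reduction; 12 comes from quinone monoketal 3 by enantioselective isopropenyl addition and two α'-alkylations that build quaternary C10.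
5. Ring order: carbocycle from the arene 4-methoxyphenol by dearomatisation (step 1), γ-lactone in step 13, oxirane in step 15.

Key step: step 13

Remark: elemane numbering is used for the target and advanced intermediates (carbocycle C5–C10 with quaternary C10, lactone C11/C12/C13 on C7 and O–C8, oxirane C1/C2 on C10, acrolein unit C3/C4/C15 on C5); β is the ring face of the C10 methyl group, α the face of the oxygen atoms on C8 and C9.

**Route**

Step 1
Reactants: 1 4-methoxyphenol; 2 methanol
Product: 3 4,4-dimethoxycyclohexa-2,5-dien-1-one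
Conditions: PhI(OAc)2 (1.1 equiv), MeOH, 0 °C to rt
Reagents that add atoms: methanol, CO
Why: Oxidative dearomatisation of a para-alkoxyphenol by a hypervalent iodine reagent, with capture of the phenoxonium ion by methanol (quinone monoketal formation), turns the flat arene into the future carbocycle; no stereocenter is formed.

Step 2
Reactants: 3 4,4-dimethoxycyclohexa-2,5-dien-1-one; 4 isopropenylboronic acid pinacol ester
Product: 5 (R)-4,4-dimethoxy-5-(prop-1-en-2-yl)cyclohex-2-en-1-one
Conditions: [Rh(OH)(cod)]2 (2.5 mol%), (R)-BINAP (5.5 mol%), KOH (0.2 equiv), 1,4-dioxane/H2O 10:1, 40 °C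
Reagents that add atoms: isopropenylboronic acid pinacol ester, CC(=C)B1OC(C)(C)C(C)(C)O1
Why: Rhodium-catalysed asymmetric conjugate addition of an alkenylboron reagent (Hayashi–Miyaura reaction) to one of the two homotopic enone arms desymmetrises the dienone and sets C5; (R)-BINAP is chosen by analogy with the facial sense known for cyclohex-2-enone, and a second addition should be slow because the remaining enone is more hindered.

Step 3
Reactants: 5 (R)-4,4-dimethoxy-5-(prop-1-en-2-yl)cyclohex-2-en-1-one; 6 iodomethane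
Product: 7 (5R,6S)-4,4-dimethoxy-6-methyl-5-(prop-1-en-2-yl)cyclohex-2-en-1-one (methyl trans to isopropenyl)
Conditions: LiN(i-Pr)2 (LDA), THF, −78 °C; MeI, −78 to −20 °C
Reagents that add atoms: iodomethane, CI
Why: Kinetic α'-enolate alkylation of the enone: only C10 can be deprotonated because the γ-position is the quaternary ketal carbon, and the methyl group enters anti to the isopropenyl group (this centre is enolised again in step 4).

Step 4
Reactants: 7 (5R,6S)-4,4-dimethoxy-6-methyl-5-(prop-1-en-2-yl)cyclohex-2-en-1-one; 8 phenyl vinyl sulfoxide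
Product: 10 (5S,6S)-6-ethenyl-4,4-dimethoxy-6-methyl-5-(prop-1-en-2-yl)cyclohex-2-en-1-one, via sulfoxide adduct 9 (not isolated)
Conditions: LiN(i-Pr)2 (LDA), THF, −78 °C; phenyl vinyl sulfoxide, −78 to 0 °C; H2O work-up; then toluene, NaHCO3, 110 °C
Reagents that add atoms: phenyl vinyl sulfoxide, C=CS(=O)c1ccccc1
Why: Michael addition of the tetrasubstituted α'-enolate to the vinyl sulfoxide (a vinyl cation equivalent) creates quaternary C10 with the new chain anti to the adjacent isopropenyl group, so the methyl group ends cis to it, and thermal syn-elimination of benzenesulfenic acid (sulfoxide pyrolysis) unveils the vinyl group.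

Step 5
Reactants: 10 (5S,6S)-6-ethenyl-4,4-dimethoxy-6-methyl-5-(prop-1-en-2-yl)cyclohex-2-en-1-one; 11 water
Product: 12 (5S,6S)-5-ethenyl-5-methyl-6-(prop-1-en-2-yl)cyclohex-2-ene-1,4-dione
Conditions: oxalic acid (10 mol%), THF/H2O 4:1, 0 °C
Reagents that add atoms: water, O
Why: Acid-catalysed ketal hydrolysis is fast for 4,4-dialkoxy enones, the ene-dione cannot aromatise because C10 is quaternary, and cold, weakly acidic conditions limit enolisation at C5.

Step 6
Reactants: 12 (5S,6S)-5-ethenyl-5-methyl-6-(prop-1-en-2-yl)cyclohex-2-ene-1,4-dione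
Product: 13 (4R,5S,6S)-6-ethenyl-4-hydroxy-6-methyl-5-(prop-1-en-2-yl)cyclohex-2-en-1-one (hydroxyl cis to isopropenyl and methyl)
Conditions: NaBH4 (1.0 equiv), CeCl3·7H2O, MeOH, −78 °C
Reagents that add atoms: none
Why: Luche 1,2-reduction should attack the less hindered C6 carbonyl (the C9 carbonyl is neopentylic beside C10) from the α face, anti to the adjacent isopropenyl group and the C10 methyl group, giving the 6β-alcohol.

Step 7
Reactants: 13 (4R,5S,6S)-6-ethenyl-4-hydroxy-6-methyl-5-(prop-1-en-2-yl)cyclohex-2-en-1-one; 14 triethylsilyl trifluoromethanesulfonate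
Product: 15 (4R,5S,6S)-6-ethenyl-6-methyl-5-(prop-1-en-2-yl)-4-[(triethylsilyl)oxy]cyclohex-2-en-1-one
Conditions: Et3SiOTf, 2,6-lutidine, CH2Cl2, −78 °C
Reagents that add atoms: triethylsilyl trifluoromethanesulfonate, CC[Si](CC)(CC)OS(=O)(=O)C(F)(F)F
Why: Silyl ether formation with a silyl triflate protects the hindered secondary alcohol as a group that survives hydride, base and carbenoid chemistry and leaves under buffered fluoride.

Step 8
Reactants: 15 (4R,5S,6S)-6-ethenyl-6-methyl-5-(prop-1-en-2-yl)-4-[(triethylsilyl)oxy]cyclohex-2-en-1-one; 16 trans-3-phenyl-2-(phenylsulfonyl)oxaziridine (Davis oxaziridine)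
Product: 18 (2R,4R,5S,6S)-6-ethenyl-2-hydroxy-6-methyl-5-(prop-1-en-2-yl)-4-[(triethylsilyl)oxy]cyclohexan-1-one, via potassium enolate 17 (not isolated)
Conditions: K[HB(s-Bu)3] (K-Selectride), THF, −78 °C; then oxaziridine 16, −78 °C; H2O
Reagents that add atoms: trans-3-phenyl-2-(phenylsulfonyl)oxaziridine, O=S(=O)(N1OC1c1ccccc1)c1ccccc1
Why: Conjugate hydride reduction (1,4-addition is favoured because the carbonyl is flanked by a quaternary carbon) gives the regiodefined C8 enolate, and enolate hydroxylation by the N-sulfonyloxaziridine should occur on the α face because the β face of C8 is flanked by the axial C10 methyl group and the axial C6 silyloxy group.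

Step 9
Reactants: 18 (2R,4R,5S,6S)-6-ethenyl-2-hydroxy-6-methyl-5-(prop-1-en-2-yl)-4-[(triethylsilyl)oxy]cyclohexan-1-one
Product: 19 (1S,2R,4R,5S,6S)-6-ethenyl-6-methyl-5-(prop-1-en-2-yl)-4-[(triethylsilyl)oxy]cyclohexane-1,2-diol (cis-diol on the α face)
Conditions: Li[HB(s-Bu)3] (L-Selectride, 2.5 equiv), THF, −78 °C; H2O
Reagents that add atoms: none
Why: Ketone reduction with a bulky trialkylborohydride proceeds by equatorial attack from the β face and should give the axial 9α-alcohol cis to the 8α-hydroxyl, as in the reduction of 4,4-dimethyl-3-keto steroids to axial alcohols.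

Step 10
Reactants: 19 (1S,2R,4R,5S,6S)-6-ethenyl-6-methyl-5-(prop-1-en-2-yl)-4-[(triethylsilyl)oxy]cyclohexane-1,2-diol; 20 2-(diethoxyphosphoryl)acetic acid
Product: 21 diol 19 2-[2-(diethoxyphosphoryl)acetate] (ester on the equatorial C8 oxygen, C9 hydroxyl free)
Conditions: DCC, DMAP (cat.), CH2Cl2, 0 °C
Reagents that add atoms: 2-(diethoxyphosphoryl)acetic acid, CCOP(=O)(CC(=O)O)OCC
Why: Carbodiimide (Steglich) esterification should select the equatorial C8 hydroxyl over the axial C9 hydroxyl, which is neopentylic beside quaternary C10.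

Step 11
Reactants: 21 diol 19 2-[2-(diethoxyphosphoryl)acetate]; 22 methacrylic anhydride
Product: 23 diol 19 1-(2-methylprop-2-enoate) 2-[2-(diethoxyphosphoryl)acetate]
Conditions: methacrylic anhydride (3 equiv), DMAP, Et3N, CH2Cl2, 40 °C
Reagents that add atoms: methacrylic anhydride, CC(=C)C(=O)OC(=O)C(C)=C
Why: DMAP-catalysed acylation of the remaining hindered alcohol installs the ester that the target carries and at the same time removes the O–H bond and deactivates the geminal C9–H bond before the carbenoid step.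

Step 12
Reactants: 23 diol 19 1-(2-methylprop-2-enoate) 2-[2-(diethoxyphosphoryl)acetate]; 24 4-acetamidobenzenesulfonyl azide
Product: 25 diol 19 1-(2-methylprop-2-enoate) 2-[2-diazo-2-(diethoxyphosphoryl)acetate]
Conditions: LiN(SiMe3)2 (1.05 equiv), THF, −78 °C; 4-acetamidobenzenesulfonyl azide, −78 °C to rt; H2O
Reagents that add atoms: 4-acetamidobenzenesulfonyl azide, CC(=O)Nc1ccc(cc1)S(=O)(=O)N=[N+]=[N-]
Why: Regitz diazo transfer to the lithium enolate of the phosphonoacetate, the most acidic C–H position of the molecule, gives the acceptor/acceptor diazo ester without touching a stereocenter.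

Step 13
Reactants: 25 diol 19 1-(2-methylprop-2-enoate) 2-[2-diazo-2-(diethoxyphosphoryl)acetate]; 26 paraformaldehyde (formaldehyde source)
Product: 28 9α-(methacryloyloxy)-6β-(triethylsilyloxy)elema-1,3,11(13)-trien-12,8α-olide (H-7 α, H-8 β, trans-fused lactone), via phosphonolactone 27 (not isolated)
Conditions: Rh2(oct)4 (2 mol%), CH2Cl2, 40 °C, slow addition of 25; solvent switch to THF; KOt-Bu (1.0 equiv), 0 °C; (CH2O)n, 0 °C to rt
Reagents that add atoms: paraformaldehyde (formaldehyde), C=O
Why: Rh2(oct)4 expels N2 from the α-diazo-α-phosphonoacetate to give an electrophilic dirhodium carbenoid that inserts, through a concerted three-centre transition state with retention at carbon, into the C–H bond held 1,5 to it, and KOt-Bu with formaldehyde then runs a Horner–Wadsworth–Emmons olefination on the crude α-phosphonolactone 27 in the same flask. The closest known reaction type is the one-pot rhodium-carbenoid C–H insertion/olefination of cyclohexyl α-diazo(phosphoryl)acetates to trans-fused α-methylene-γ-butyrolactones. The γ-lactone is closed by 1,5-C–H insertion through a five-membered array (C8–O–C12–C11 plus C7), and the ring fusion should be trans because the equatorial ester reaches the equatorial C7–H bond. The new C7 stereocenter is fixed by the chair of the carbocycle (axial C10 methyl, equatorial C5 isopropenyl), which makes the β-hydrogen on C7 the equatorial one, and by retention in the insertion; the C11 centre of 27 is erased by the olefination. The step needs site selectivity for C7–H over C9–H and over the alkenes: C9–H is deactivated by its methacrylate oxygen and shielded by quaternary C10, the five-membered insertion should outrun medium-ring cyclopropanation of the C10 vinyl and C5 isopropenyl groups, and the acrylate-type alkenes are electron-poor.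

Step 14
Reactants: 28 9α-(methacryloyloxy)-6β-(triethylsilyloxy)elema-1,3,11(13)-trien-12,8α-olide; 29 tert-butyl hydroperoxide
Product: 31 9α-(methacryloyloxy)-15-oxo-6β-(triethylsilyloxy)elema-1,3,11(13)-trien-12,8α-olide, via allylic alcohol 30 (not isolated)
Conditions: SeO2 (0.5 equiv), t-BuOOH (2 equiv), CH2Cl2, rt; aqueous work-up; then Dess–Martin periodinane, NaHCO3, CH2Cl2, 0 °C
Reagents that add atoms: tert-butyl hydroperoxide, CC(C)(C)OO (oxygen relayed through SeO2)
Why: Selenium dioxide allylic oxidation (ene reaction then [2,3]-shift) should attack only the electron-rich isopropenyl group at its methyl group, since the vinyl group has no allylic hydrogen and the other alkenes are conjugated to carbonyl groups, and Dess–Martin oxidation converges the alcohol/enal mixture on the enal.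

Step 15
Reactants: 31 9α-(methacryloyloxy)-15-oxo-6β-(triethylsilyloxy)elema-1,3,11(13)-trien-12,8α-olide; 32 hydrogen peroxide
Product: 33 (1R)-1,2-epoxy-9α-(methacryloyloxy)-15-oxo-6β-(triethylsilyloxy)elema-3,11(13)-dien-12,8α-olide
Conditions: [Ti(μ-O)(salalen)]2 (5 mol%, ligand enantiomer that converts 1-alkenes into (R)-2-alkyloxiranes), 30% aq. H2O2 (1.5 equiv), CH2Cl2, pH 7 buffer, rt
Reagents that add atoms: hydrogen peroxide, OO
Why: Titanium-salalen-catalysed asymmetric epoxidation with aqueous hydrogen peroxide is selective for non-conjugated terminal alkenes, so only the C10 vinyl group should react, and the C1 stereocenter is set by the catalyst rather than by the substrate.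

Step 16
Reactants: 33 (1R)-1,2-epoxy-9α-(methacryloyloxy)-15-oxo-6β-(triethylsilyloxy)elema-3,11(13)-dien-12,8α-olide
Product: 34 (1R)-1,2-epoxy-6β-hydroxy-9α-(methacryloyloxy)-15-oxoelema-3,11(13)-dien-12,8α-olide (CNP0124638.2)
Conditions: Bu4NF/AcOH (1:1), THF, 0 °C
Reagents that add atoms: none
Why: Buffered fluoride desilylation removes the triethylsilyl ether under near-neutral conditions that the oxirane, the enal and both acrylate units should tolerate and that avoid base-induced migration of the lactone to the C6 oxygen.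

**Compound list**
1 | 4-methoxyphenol | COc1ccc(O)cc1 | starting material
2 | methanol | CO | starting material
3 | 4,4-dimethoxycyclohexa-2,5-dien-1-one | COC1(OC)C=CC(=O)C=C1 | intermediate
4 | isopropenylboronic acid pinacol ester | CC(=C)B1OC(C)(C)C(C)(C)O1 | starting material
5 | (R)-4,4-dimethoxy-5-(prop-1-en-2-yl)cyclohex-2-en-1-one | O=C1C=CC(OC)(OC)[C@@H](C(C)=C)C1 | intermediate
6 | iodomethane | CI | starting material
7 | (5R,6S)-4,4-dimethoxy-6-methyl-5-(prop-1-en-2-yl)cyclohex-2-en-1-one | O=C1C=CC(OC)(OC)[C@@H](C(C)=C)[C@@H]1C | intermediate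
8 | phenyl vinyl sulfoxide | C=CS(=O)c1ccccc1 | starting material
9 | (5S,6S)-4,4-dimethoxy-6-methyl-6-[2-(phenylsulfinyl)ethyl]-5-(prop-1-en-2-yl)cyclohex-2-en-1-one (mixture at sulfur) | O=C1C=CC(OC)(OC)[C@@H](C(C)=C)[C@]1(C)CCS(=O)c1ccccc1 | intermediate
10 | (5S,6S)-6-ethenyl-4,4-dimethoxy-6-methyl-5-(prop-1-en-2-yl)cyclohex-2-en-1-one | O=C1C=CC(OC)(OC)[C@@H](C(C)=C)[C@]1(C)C=C | intermediate
11 | water | O | starting material
12 | (5S,6S)-5-ethenyl-5-methyl-6-(prop-1-en-2-yl)cyclohex-2-ene-1,4-dione | O=C1C=CC(=O)[C@@H](C(C)=C)[C@]1(C)C=C | intermediate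
13 | (4R,5S,6S)-6-ethenyl-4-hydroxy-6-methyl-5-(prop-1-en-2-yl)cyclohex-2-en-1-one | O=C1C=C[C@@H](O)[C@@H](C(C)=C)[C@]1(C)C=C | intermediate
14 | triethylsilyl trifluoromethanesulfonate | CC[Si](CC)(CC)OS(=O)(=O)C(F)(F)F | starting material
15 | (4R,5S,6S)-6-ethenyl-6-methyl-5-(prop-1-en-2-yl)-4-[(triethylsilyl)oxy]cyclohex-2-en-1-one | O=C1C=C[C@@H](O[Si](CC)(CC)CC)[C@@H](C(C)=C)[C@]1(C)C=C | intermediate
16 | trans-3-phenyl-2-(phenylsulfonyl)oxaziridine | O=S(=O)(N1OC1c1ccccc1)c1ccccc1 | starting material
17 | potassium enolate of the 2,3-dihydro derivative of 15 | [K+].[O-]C1=CC[C@@H](O[Si](CC)(CC)CC)[C@@H](C(C)=C)[C@]1(C)C=C | intermediate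
18 | (2R,4R,5S,6S)-6-ethenyl-2-hydroxy-6-methyl-5-(prop-1-en-2-yl)-4-[(triethylsilyl)oxy]cyclohexan-1-one | O=C1[C@H](O)C[C@@H](O[Si](CC)(CC)CC)[C@@H](C(C)=C)[C@]1(C)C=C | intermediate
19 | (1S,2R,4R,5S,6S)-6-ethenyl-6-methyl-5-(prop-1-en-2-yl)-4-[(triethylsilyl)oxy]cyclohexane-1,2-diol | O[C@@H]1[C@H](O)C[C@@H](O[Si](CC)(CC)CC)[C@@H](C(C)=C)[C@]1(C)C=C | intermediate
20 | 2-(diethoxyphosphoryl)acetic acid | CCOP(=O)(CC(=O)O)OCC | starting material
21 | diol 19 2-[2-(diethoxyphosphoryl)acetate] | O[C@@H]1[C@H](OC(=O)CP(=O)(OCC)OCC)C[C@@H](O[Si](CC)(CC)CC)[C@@H](C(C)=C)[C@]1(C)C=C | intermediate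
22 | methacrylic anhydride | CC(=C)C(=O)OC(=O)C(C)=C | starting material
23 | diol 19 1-(2-methylprop-2-enoate) 2-[2-(diethoxyphosphoryl)acetate] | C=C(C)C(=O)O[C@@H]1[C@H](OC(=O)CP(=O)(OCC)OCC)C[C@@H](O[Si](CC)(CC)CC)[C@@H](C(C)=C)[C@]1(C)C=C | intermediate
24 | 4-acetamidobenzenesulfonyl azide | CC(=O)Nc1ccc(cc1)S(=O)(=O)N=[N+]=[N-] | starting material
25 | diol 19 1-(2-methylprop-2-enoate) 2-[2-diazo-2-(diethoxyphosphoryl)acetate] | C=C(C)C(=O)O[C@@H]1[C@H](OC(=O)C(=[N+]=[N-])P(=O)(OCC)OCC)C[C@@H](O[Si](CC)(CC)CC)[C@@H](C(C)=C)[C@]1(C)C=C | intermediate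
26 | paraformaldehyde (formaldehyde) | C=O | starting material
27 | 11-(diethoxyphosphoryl)-9α-(methacryloyloxy)-6β-(triethylsilyloxy)elema-1,3-dien-12,8α-olide (mixture at C11) | C=C(C)C(=O)O[C@@H]1[C@@H]2OC(=O)C(P(=O)(OCC)OCC)[C@H]2[C@@H](O[Si](CC)(CC)CC)[C@@H](C(C)=C)[C@]1(C)C=C | intermediate
28 | 9α-(methacryloyloxy)-6β-(triethylsilyloxy)elema-1,3,11(13)-trien-12,8α-olide | C=C(C)C(=O)O[C@@H]1[C@@H]2OC(=O)C(=C)[C@H]2[C@@H](O[Si](CC)(CC)CC)[C@@H](C(C)=C)[C@]1(C)C=C | intermediate
29 | tert-butyl hydroperoxide | CC(C)(C)OO | starting material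
30 | 15-hydroxy-9α-(methacryloyloxy)-6β-(triethylsilyloxy)elema-1,3,11(13)-trien-12,8α-olide | C=C(C)C(=O)O[C@@H]1[C@@H]2OC(=O)C(=C)[C@H]2[C@@H](O[Si](CC)(CC)CC)[C@@H](C(=C)CO)[C@]1(C)C=C | intermediate
31 | 9α-(methacryloyloxy)-15-oxo-6β-(triethylsilyloxy)elema-1,3,11(13)-trien-12,8α-olide | C=C(C)C(=O)O[C@@H]1[C@@H]2OC(=O)C(=C)[C@H]2[C@@H](O[Si](CC)(CC)CC)[C@@H](C(=C)C=O)[C@]1(C)C=C | intermediate
32 | hydrogen peroxide | OO | starting material
33 | (1R)-1,2-epoxy-9α-(methacryloyloxy)-15-oxo-6β-(triethylsilyloxy)elema-3,11(13)-dien-12,8α-olide | C=C(C)C(=O)O[C@@H]1[C@@H]2OC(=O)C(=C)[C@H]2[C@@H](O[Si](CC)(CC)CC)[C@@H](C(=C)C=O)[C@]1(C)[C@@H]1CO1 | intermediate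
34 | (1R)-1,2-epoxy-6β-hydroxy-9α-(methacryloyloxy)-15-oxoelema-3,11(13)-dien-12,8α-olide (CNP0124638.2) | C=C(C)C(=O)O[C@@H]1[C@@H]2OC(=O)C(=C)[C@H]2[C@@H](O)[C@@H](C(=C)C=O)[C@]1(C)[C@@H]1CO1 | target

**Step count and risks**
Total steps: 16. Longest linear sequence: 16 steps (fully linear from 1).

Steps most likely to fail:

Step 13. The carbenoid may be diverted: addition to the C10 vinyl group, insertion at C9–H, or insertion into the axial C7–H bond giving the cis-fused lactone. The fallback sets out from diol 19 and separates site control from methylenation. Acylation of the equatorial hydroxyl with bromoacetyl bromide/pyridine gives the bromoacetate F1. N,N'-Ditosylhydrazine with DBU converts it into the diazoacetate F2, and methacrylic anhydride/DMAP then gives the methacrylate diazoacetate F3. Decomposition with a chiral dirhodium carboxamidate (Rh2(4S-MPPIM)4 or its enantiomer, whichever is matched) lets the catalyst steer the acceptor-only carbenoid into the equatorial C7–H bond, giving the α-unsubstituted trans-lactone F4. A Mannich reaction of its lithium enolate with dimethyl(methylidene)ammonium iodide gives the amine F5; quaternisation with iodomethane and elimination with NaHCO3 bring the route back at 28.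

Step 15. Oxygen transfer to the neopentyl-type vinyl group may be slow or poorly face-selective, and the aldehyde may be over-oxidised by the peroxide. The fallback sets out from 31. Dimethyldioxirane in acetone at 0 °C epoxidises the only electron-rich alkene without facial bias and gives 33 together with its epoxide epimer F6. Hydrolytic kinetic resolution of the mixture with (salen)Co(OAc) (trivalent cobalt, the enantiomer that hydrolyses (S)-configured 2-alkyloxiranes) and a slight excess of water relative to F6 opens F6 to the diol F7. F7 is removed by chromatography, and the route continues from 33.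

Step 8. Oxygen may be delivered to the β face of the enolate, or 1,2-reduction may compete with conjugate reduction. The fallback sets out from 15 and corrects the centre by inversion instead of by face selection. The same reductive hydroxylation is run, and the C8-epimeric ketol F8, if it predominates, is esterified under Mitsunobu conditions (4-nitrobenzoic acid, PPh3, diisopropyl azodicarboxylate; SN2 at C8) to the 8α-ester F9. Methanolysis (K2CO3, MeOH, 0 °C) returns to the route at 18.

**Further compounds**
F1 | step 13 | diol 19 2-(2-bromoacetate) | O[C@@H]1[C@H](OC(=O)CBr)C[C@@H](O[Si](CC)(CC)CC)[C@@H](C(C)=C)[C@]1(C)C=C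
F2 | step 13 | diol 19 2-(2-diazoacetate) | O[C@@H]1[C@H](OC(=O)C=[N+]=[N-])C[C@@H](O[Si](CC)(CC)CC)[C@@H](C(C)=C)[C@]1(C)C=C
F3 | step 13 | diol 19 1-(2-methylprop-2-enoate) 2-(2-diazoacetate) | C=C(C)C(=O)O[C@@H]1[C@H](OC(=O)C=[N+]=[N-])C[C@@H](O[Si](CC)(CC)CC)[C@@H](C(C)=C)[C@]1(C)C=C
F4 | step 13 | 9α-(methacryloyloxy)-6β-(triethylsilyloxy)-13-norelema-1,3-dien-12,8α-olide (trans-fused, α-CH2 lactone) | C=C(C)C(=O)O[C@@H]1[C@@H]2OC(=O)C[C@H]2[C@@H](O[Si](CC)(CC)CC)[C@@H](C(C)=C)[C@]1(C)C=C
F5 | step 13 | 13-(dimethylamino)-9α-(methacryloyloxy)-6β-(triethylsilyloxy)elema-1,3-dien-12,8α-olide (mixture at C11) | C=C(C)C(=O)O[C@@H]1[C@@H]2OC(=O)C(CN(C)C)[C@H]2[C@@H](O[Si](CC)(CC)CC)[C@@H](C(C)=C)[C@]1(C)C=C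
F6 | step 15 | (1S)-epoxide epimer of 33 | C=C(C)C(=O)O[C@@H]1[C@@H]2OC(=O)C(=C)[C@H]2[C@@H](O[Si](CC)(CC)CC)[C@@H](C(=C)C=O)[C@]1(C)[C@H]1CO1
F7 | step 15 | 1,2-diol from hydrolysis of F6 | C=C(C)C(=O)O[C@@H]1[C@@H]2OC(=O)C(=C)[C@H]2[C@@H](O[Si](CC)(CC)CC)[C@@H](C(=C)C=O)[C@]1(C)[C@H](O)CO
F8 | step 8 | C2 epimer of 18 (hydroxyl on the β face) | O=C1[C@@H](O)C[C@@H](O[Si](CC)(CC)CC)[C@@H](C(C)=C)[C@]1(C)C=C
F9 | step 8 | 4-nitrobenzoate of 18 | O=C1[C@H](OC(=O)c2ccc(cc2)[N+](=O)[O-])C[C@@H](O[Si](CC)(CC)CC)[C@@H](C(C)=C)[C@]1(C)C=C
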